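## Retrosynthetic overview

1. The two imide C–N bonds are cut last. This leads back to the centrosymmetric 2,4-diarylcyclobutane-1,3-dicarboxylic acid (α-truxillic pattern) and two molecules of 5,6-dihydropyridin-2(1H)-one.
2. Feature used: round the cyclobutane the carbons bear aryl, acyl, aryl, acyl. The same sequence sits on C6, C5, C4 and C3 of a 4,6-diaryl-2-oxo-2H-pyran-5-carboxylate, where C3 has the ring carbonyl C2 as its acyl group. A single C3–C6 bond therefore makes the whole carbon core.
3. Diacid ⇒ mono-ester ⇒ cyclobutene acid (syn H2 on the carboxyl face) ⇒ 2-oxabicyclo[2.2.0]hex-5-en-3-one (hydride to C5, C1–O bond cleaved) ⇒ pyranone (photochemical 4π closure).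
4. Pyranone ⇒ aroylacetate + arylpropiolate (Michael addition–lactonisation). Arylpropiolate ⇒ aryl iodide + ethyl propiolate.
5. Ring order: pyranone (step 2), cyclobutene plus β-lactone from it (step 3), β-lactone opened (step 4), cyclobutane (step 5). The lactam rings are bought.

Key step: step 3

Remark on the chemistry: the target is the (1α,2α,3β,4β) isomer (aryls trans, acyls trans) with an inversion centre in the middle of the cyclobutane, so the given stereo-SMILES describes an achiral compound without an enantiomer; only relative configuration has to be controlled, and the chiral intermediates from the photoproduct to the mono-ester are made as racemates (one enantiomer drawn) that both end in the same target.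

## Route

Step 1
Reactants: 1 5-iodo-1,2,3-trimethoxybenzene; 2 ethyl propiolate
Product: 3 ethyl 3-(3,4,5-trimethoxyphenyl)prop-2-ynoate
Conditions: PdCl2(PPh3)2 (2 mol %), CuI (4 mol %), K2CO3 (2 equiv), 2 (3 equiv, slow addition), THF, 65 °C
Reagents that add atoms: none
Why: Sonogashira coupling (oxidative addition of Pd(0) into the aryl–iodine bond, transmetalation from the copper acetylide of 2), run with an inorganic base because an amine would add to the propiolate in Michael fashion.

Step 2
Reactants: 3 ethyl 3-(3,4,5-trimethoxyphenyl)prop-2-ynoate; 4 ethyl 3-oxo-3-(3,4,5-trimethoxyphenyl)propanoate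
Product: 6 ethyl 2-oxo-4,6-bis(3,4,5-trimethoxyphenyl)-2H-pyran-5-carboxylate, via Michael adduct 5 (not isolated)
Conditions: NaOEt (0.2 equiv), EtOH, reflux; AcOH quench, crystallisation on cooling
Reagents that add atoms: none
Why: Base-catalysed Michael addition of the β-keto ester carbon to the alkynoate β-carbon gives 5, whose enolate oxygen is acylated by the cis-placed former propiolate ester (the classical addition–lactonisation synthesis of 2-pyranones); 4 has no γ-hydrogen, so no carbocyclic condensation competes, and ethoxide is regenerated.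

Step 3
Reactants: 6 ethyl 2-oxo-4,6-bis(3,4,5-trimethoxyphenyl)-2H-pyran-5-carboxylate
Product: 7 rac-ethyl 3-oxo-1,5-bis(3,4,5-trimethoxyphenyl)-2-oxabicyclo[2.2.0]hex-5-ene-6-carboxylate (cis-fused)
Conditions: hν (365 nm LED), degassed THF (5 mM), −30 °C, FEP flow coil; concentrated at ≤ −10 °C and carried on at once as a cold solution
Reagents that add atoms: none
Why: Proposed new method: excitation of the pyranone to S1 should trigger a disrotatory 4π electrocyclisation of the C3=C4–C5=C6 diene that joins C3 to C6; the closest known reaction is the photochemical valence isomerisation of 2-pyranone itself and of coumalate esters to 2-oxabicyclo[2.2.0]hex-5-en-3-ones, which has not been shown with aryl groups at C4 and C6. The one new bond closes the cyclobutene (4π, disrotatory) and at the same time cuts the six-membered ring down to the β-lactone. Both new stereocentres, C1 and C4 of 7, are bridgeheads of a 4/4 fusion that can only be cis, so ring size fixes the relative configuration, and the two senses of disrotation give the racemate, which suffices for an achiral target. Closure must win over α-cleavage to the ketene, over dimerisation and over secondary loss of CO2: the ketene recloses to 6 in an aprotic, non-nucleophilic medium, high dilution and the twisted aryl groups on a fully substituted diene disfavour dimers, and 7 keeps only a cinnamate-type chromophore that should be nearly transparent at 365 nm. Ionisation of the benzylic, allylic C1–O bond followed by re-closure at C5 is degenerate, because the cyclobutenyl cation bears the same aryl group at both ends, so it only interconverts the enantiomers of 7.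

Step 4
Reactants: 7 rac-ethyl 3-oxo-1,5-bis(3,4,5-trimethoxyphenyl)-2-oxabicyclo[2.2.0]hex-5-ene-6-carboxylate
Product: 9 rac-cis-3-(ethoxycarbonyl)-2,4-bis(3,4,5-trimethoxyphenyl)cyclobut-2-ene-1-carboxylic acid (C1 carboxyl and C4 aryl on the same face), via silyl ester 8 (not isolated)
Conditions: Cu(OAc)2·H2O (5 mol %), 1,2-bis(diphenylphosphino)benzene (5 mol %), (EtO)2MeSiH (1.1 equiv), THF–toluene, −30 → 0 °C; then 10 % aq citric acid, 0 °C; product kept at or below 20 °C
Reagents that add atoms: diethoxy(methyl)silane, CCO[SiH](C)OCC (its silyl group is held only in 8; only its hydride stays in 9)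
Why: Proposed new method: the ligated copper hydride should hydrocuprate the strained enoate C5=C6 of 7 with hydride going to C5 on the exo face (the face of C4–H, anti to the C1–O bond), the copper enolate at C6 then expels the carboxylate from C1 (E1cB, net anti SN2′) with release of the β-lactone and bicycle strain, which leaves the former C5 aryl cis to the carboxyl group, and the copper carboxylate is turned over by the silane to 8; the closest known reactions are the CuH-catalysed SN2′ reduction of Morita–Baylis–Hillman acetates and the anti SN2′ opening of the parent bicyclic lactone by organocopper reagents.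

Step 5
Reactants: 9 rac-cis-3-(ethoxycarbonyl)-2,4-bis(3,4,5-trimethoxyphenyl)cyclobut-2-ene-1-carboxylic acid
Product: 10 rac-(1α,2α,3β,4β)-3-(ethoxycarbonyl)-2,4-bis(3,4,5-trimethoxyphenyl)cyclobutane-1-carboxylic acid (aryls trans, acyls trans; each acyl cis to one neighbouring aryl and trans to the other)
Conditions: [Ir(cod)(PCy3)(py)]BArF (10 mol %), H2 (50 bar), CH2Cl2, 0 °C → rt
Reagents that add atoms: none
Why: Proposed new method: the carboxyl oxygen at C1 of 9 should bind the cationic iridium dihydride and hold it on its own face of the C2=C3 bond, so that both hydrogens arrive syn on that face against the steric bias and push the C2 aryl and the C3 ester to the opposite face, setting both new stereocentres (C2 aryl trans to the C4 aryl, C3 ester trans to the C1 carboxyl); the closest known reaction is the hydroxyl-, amide-, ester- and carboxyl-directed hydrogenation of cyclic tri- and tetrasubstituted alkenes with cationic iridium catalysts of this type, not yet shown on a 2-arylcyclobutene-1-carboxylate.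

Step 6
Reactants: 10 rac-(1α,2α,3β,4β)-3-(ethoxycarbonyl)-2,4-bis(3,4,5-trimethoxyphenyl)cyclobutane-1-carboxylic acid
Product: 12 (1α,2α,3β,4β)-2,4-bis(3,4,5-trimethoxyphenyl)cyclobutane-1,3-dicarboxylic acid (centrosymmetric, achiral), via dilithium dicarboxylate 11 (not isolated)
Conditions: LiOH·H2O (4 equiv), THF–MeOH–H2O, 40 °C; then 1 M HCl, 0 °C
Reagents that add atoms: lithium hydroxide, [Li+].[OH-]
Why: Saponification (BAc2) of the ethyl ester; with the aryls trans, each acyl is cis to one aryl in either epimer, and the trans-diacyl arrangement avoids three neighbouring substituents on one face, so it is expected to be the more stable one and any enolisation should not drain the material.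

Step 7
Reactants: 12 (1α,2α,3β,4β)-2,4-bis(3,4,5-trimethoxyphenyl)cyclobutane-1,3-dicarboxylic acid
Product: 13 (1α,2α,3β,4β)-2,4-bis(3,4,5-trimethoxyphenyl)cyclobutane-1,3-dicarbonyl dichloride
Conditions: (COCl)2 (3 equiv), DMF (cat.), CH2Cl2, 0 °C → rt; evaporated, used crude
Reagents that add atoms: oxalyl chloride, O=C(Cl)C(=O)Cl
Why: Acid chloride formation through the Vilsmeier-type chloroiminium species runs without base, so neither ketene nor enolate forms and the four stereocentres are kept, and the trans-1,3 acyl groups cannot close a cyclic anhydride.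

Step 8
Reactants: 13 (1α,2α,3β,4β)-2,4-bis(3,4,5-trimethoxyphenyl)cyclobutane-1,3-dicarbonyl dichloride; 14 5,6-dihydropyridin-2(1H)-one
Product: 16 piplartine-dimer A, via lithium lactamate 15 (not isolated)
Conditions: 14 (2.2 equiv), LiHMDS (2.1 equiv), THF, −78 °C; then 13 in THF, −78 → −40 °C; aq NH4Cl
Reagents that add atoms: lithium hexamethyldisilazide, [Li]N([Si](C)(C)C)[Si](C)(C)C (its lithium is held only in 15)
Why: Twofold N-acylation of the preformed lithium lactamate by the acid chloride (imide formation as used for N-acyl dihydropyridinones of the piplartine type); attack by nitrogen at −78 °C should be faster than deprotonation next to the acyl chloride, and no tertiary amine is present to form a ketene, so the configuration is kept and the lactam alkenes enter only after all reductions.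

## Compound list

1 | 5-iodo-1,2,3-trimethoxybenzene | COc1cc(I)cc(OC)c1OC | starting material
2 | ethyl propiolate | CCOC(=O)C#C | starting material
3 | ethyl 3-(3,4,5-trimethoxyphenyl)prop-2-ynoate | CCOC(=O)C#Cc1cc(OC)c(OC)c(OC)c1 | intermediate
4 | ethyl 3-oxo-3-(3,4,5-trimethoxyphenyl)propanoate | CCOC(=O)CC(=O)c1cc(OC)c(OC)c(OC)c1 | starting material
5 | diethyl (E)-2-(3,4,5-trimethoxybenzoyl)-3-(3,4,5-trimethoxyphenyl)pent-3-enedioate (C2 labile, not assigned) | CCOC(=O)/C=C(/c1cc(OC)c(OC)c(OC)c1)C(C(=O)OCC)C(=O)c1cc(OC)c(OC)c(OC)c1 | intermediate (not isolated)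
6 | ethyl 2-oxo-4,6-bis(3,4,5-trimethoxyphenyl)-2H-pyran-5-carboxylate | CCOC(=O)c1c(-c2cc(OC)c(OC)c(OC)c2)cc(=O)oc1-c1cc(OC)c(OC)c(OC)c1 | intermediate
7 | rac-ethyl 3-oxo-1,5-bis(3,4,5-trimethoxyphenyl)-2-oxabicyclo[2.2.0]hex-5-ene-6-carboxylate, cis-fused | O=C1O[C@@]2(c3cc(OC)c(OC)c(OC)c3)C(C(=O)OCC)=C(c3cc(OC)c(OC)c(OC)c3)[C@@H]12 | intermediate
8 | rac-diethoxy(methyl)silyl ester of 9 | CCO[Si](C)(OCC)OC(=O)[C@@H]1[C@H](c2cc(OC)c(OC)c(OC)c2)C(C(=O)OCC)=C1c3cc(OC)c(OC)c(OC)c3 | intermediate (not isolated)
9 | rac-cis-3-(ethoxycarbonyl)-2,4-bis(3,4,5-trimethoxyphenyl)cyclobut-2-ene-1-carboxylic acid | OC(=O)[C@@H]1[C@H](c2cc(OC)c(OC)c(OC)c2)C(C(=O)OCC)=C1c3cc(OC)c(OC)c(OC)c3 | intermediate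
10 | rac-(1α,2α,3β,4β)-3-(ethoxycarbonyl)-2,4-bis(3,4,5-trimethoxyphenyl)cyclobutane-1-carboxylic acid | OC(=O)[C@@H]1[C@H](c2cc(OC)c(OC)c(OC)c2)[C@@H](C(=O)OCC)[C@H]1c3cc(OC)c(OC)c(OC)c3 | intermediate
11 | dilithium (1α,2α,3β,4β)-2,4-bis(3,4,5-trimethoxyphenyl)cyclobutane-1,3-dicarboxylate | COc1cc([C@H]2[C@H](C(=O)[O-])[C@H](c3cc(OC)c(OC)c(OC)c3)[C@H]2C(=O)[O-])cc(OC)c1OC.[Li+].[Li+] | intermediate (not isolated)
12 | (1α,2α,3β,4β)-2,4-bis(3,4,5-trimethoxyphenyl)cyclobutane-1,3-dicarboxylic acid | COc1cc([C@H]2[C@H](C(=O)O)[C@H](c3cc(OC)c(OC)c(OC)c3)[C@H]2C(=O)O)cc(OC)c1OC | intermediate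
13 | (1α,2α,3β,4β)-2,4-bis(3,4,5-trimethoxyphenyl)cyclobutane-1,3-dicarbonyl dichloride | COc1cc([C@H]2[C@H](C(=O)Cl)[C@H](c3cc(OC)c(OC)c(OC)c3)[C@H]2C(=O)Cl)cc(OC)c1OC | intermediate
14 | 5,6-dihydropyridin-2(1H)-one | O=C1C=CCCN1 | starting material
15 | lithium salt of 5,6-dihydropyridin-2(1H)-one (N-lithio lactam) | [Li]N1CCC=CC1=O | intermediate (not isolated)
16 | piplartine-dimer A | COc1cc([C@H]2[C@H](C(=O)N3CCC=CC3=O)[C@H](c3cc(OC)c(OC)c(OC)c3)[C@H]2C(=O)N2CCC=CC2=O)cc(OC)c1OC | target

## Step count and risks

Total step count: 8. Longest linear sequence: 8 steps (1 → 3 → 6 → 7 → 9 → 10 → 12 → 13 → 16).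

**Step 3.**
- What may go wrong: the excited diaryl pyranone may relax without reaction through aryl twisting. It may also drain through ketene formation or dimerisation. The strained photoproduct may revert or lose carbon dioxide during cold handling.
- Fallback: it sets out from 1 and uses known chemistry. A Heck reaction of 1 with acrylic acid (Pd(OAc)2, NaOAc, DMF, 110 °C, acidic work-up) should give (E)-3-(3,4,5-trimethoxyphenyl)prop-2-enoic acid F1.
- Crystals of this acid are grown in the head-to-tail, centrosymmetric-pair packing and irradiated in the solid state (Pyrex-filtered mercury lamp). Under topochemical control this should give the head-to-tail [2+2] dimer with aryls trans and acyls trans.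
- That dimer is diacid 12, where the route is rejoined before step 7.

**Step 5.**
- What may go wrong: the metal may fail to bind on the face that carries both the carboxyl and the aryl group. Hydrogen would then arrive from the open face, or not at all. On long standing the cyclobutene may also open in a conrotatory sense.
- Fallback: it sets out from 9 and replaces the weak carboxyl anchor by a hydroxyl group through a redox detour. Chemoselective reduction of the acid (BH3·THF, 0 °C; the electron-poor tetrasubstituted alkene and the ester should stay) should give rac-ethyl cis-3-(hydroxymethyl)-2,4-bis(3,4,5-trimethoxyphenyl)cyclobut-1-ene-1-carboxylate F2.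
- Hydroxyl-directed hydrogenation of this homoallylic alcohol ([Ir(cod)(PCy3)(py)]PF6, H2, CH2Cl2) is the best-established case of directed delivery to hindered tetrasubstituted alkenes. It should give rac-ethyl (1α,2α,3β,4β)-3-(hydroxymethyl)-2,4-bis(3,4,5-trimethoxyphenyl)cyclobutane-1-carboxylate F3.
- Oxidation of the primary alcohol (TEMPO, PhI(OAc)2, MeCN–H2O) comes back to the route at 10.

**Step 4.**
- What may go wrong: hydrocupration of the tetrasubstituted enoate may be too slow at the temperatures at which the bicyclic lactone survives. Facial selectivity may be poor, because the exo face also carries the C1 aryl group. The newly formed enoate may be reduced further.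
- Fallback: it sets out from 7 and changes the mechanism from conjugate hydride addition to ionisation. Pd(0) (Pd2(dba)3, PBu3, HCO2H–Et3N, THF, −20 → 0 °C; Tsuji–Trost-type formate hydrogenolysis) should ionise the allylic C1–O bond anti to the carboxylate, to a symmetric 1,3-diaryl π-allyl complex.
- Hydride is then passed from palladium to either allyl terminus on the exo face. After an acid wash this gives the same cis acid 9, where the route is rejoined. No compound outside the list is made (F0).

## Further compounds

F1 | step 3 | (E)-3-(3,4,5-trimethoxyphenyl)prop-2-enoic acid | COc1cc(/C=C/C(=O)O)cc(OC)c1OC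
F2 | step 5 | rac-ethyl cis-3-(hydroxymethyl)-2,4-bis(3,4,5-trimethoxyphenyl)cyclobut-1-ene-1-carboxylate | OC[C@@H]1[C@H](c2cc(OC)c(OC)c(OC)c2)C(C(=O)OCC)=C1c3cc(OC)c(OC)c(OC)c3
F3 | step 5 | rac-ethyl (1α,2α,3β,4β)-3-(hydroxymethyl)-2,4-bis(3,4,5-trimethoxyphenyl)cyclobutane-1-carboxylate | OC[C@@H]1[C@H](c2cc(OC)c(OC)c(OC)c2)[C@@H](C(=O)OCC)[C@H]1c3cc(OC)c(OC)c(OC)c3
F0 | step 4 | none | none
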